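The plan hinges on the quaternary C4 of ring A (labdane numbering), which carries the C18 methyl and the oxygenated C19: C19 is treated as a carbon expelled from a larger ring. (R)-Carvone supplies ring B and C5; double α′-alkylation sets C10, and ring-closing metathesis builds a trans-fused cycloheptene containing C19 between C3 and C4. In the key step the derived 4β,19β-epoxide rearranges under BF3: C3 migrates from C19 to C4, contracting the seven-membered ring to ring A while creating the C4 stereocentre with inversion and unmasking C19 as the axial formyl group. The enone of ring B then delivers C9, C7 and C8.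

Key step: step 7

Remark: labdane numbers are used for all intermediates; in 5 and 8–12 the future C19 is a member of the seven-membered ring, between C3 and C4, and α means the face opposite the C10 methyl.

Step 1
Reactants: 1 (R)-(−)-carvone
Product: 2 trans-6-methylcarvone
Conditions: LiN(i-Pr)2, THF, −78 °C; MeI, −78 → 0 °C
Reagents that add atoms: iodomethane (CI)
Why: Kinetic α′-deprotonation of the cross-conjugated enone and SN2 methylation anti to the isopropenyl group should give mainly the trans isomer, and this centre (future C10) is planarised again in step 2 (enolate alkylation).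

Step 2
Reactants: 2 trans-6-methylcarvone; 3 5-iodopent-1-ene
Product: 4 6-methyl-6-(pent-4-enyl)carvone (pentenyl trans to isopropenyl)
Conditions: LiN(i-Pr)2, THF, −78 °C; HMPA; 3, −78 °C → rt
Reagents that add atoms: none
Why: The tetrasubstituted α′-enolate should be alkylated on the face anti to the neighbouring isopropenyl group, which places the pentenyl chain trans and the methyl cis to it and so sets the quaternary C10 (enolate alkylation under 1,2-induction).

Step 3
Reactants: 4 6-methyl-6-(pent-4-enyl)carvone
Product: 5 trans-fused bicyclic dienone (9-oxo; C7=C8; C4=C19)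
Conditions: second-generation Grubbs catalyst (5 mol%), CH2Cl2 (5 mM), 40 °C
Reagents that add atoms: none
Why: Ring-closing metathesis between the terminal alkene and the isopropenyl group, held trans on adjacent carbons, should close the trans-fused cycloheptene with loss of ethylene, the electron-poor enone alkene being inert.

Step 4
Reactants: 5 trans-fused bicyclic dienone; 6 (4-bromobut-1-yn-1-yl)trimethylsilane
Product: 8 tertiary allylic alcohol at C9, via butynyl Grignard reagent 7 (not isolated)
Conditions: 6, Mg, THF, rt; anhydrous CeCl3, THF, −78 °C; then 5, −78 → 0 °C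
Reagents that add atoms: none
Why: CeCl3-promoted Grignard 1,2-addition to the hindered enone carbonyl should suppress enolisation, hydride transfer and 1,4-addition and is expected anti to the angular methyl, the new carbinol centre being erased in step 5.

Step 5
Reactants: 8 tertiary allylic alcohol at C9
Product: 9 transposed enone (7-oxo; C8=C9)
Conditions: [C5H5NH][CrO3Cl], 4 Å molecular sieves, CH2Cl2, rt
Reagents that add atoms: none
Why: In a Babler–Dauben oxidative transposition the chromate ester of the tertiary allylic alcohol should shift [3,3] to C7 and be oxidised there, leaving the side chain on the enone β-carbon C9.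

Step 6
Reactants: 9 transposed enone
Product: 12 epoxy enone (4β,19β-oxirane; terminal alkyne), via bromohydrin 10 (not isolated), via silyl epoxide 11 (not isolated)
Conditions: NBS, THF–H2O (4:1), 0 °C; then K2CO3, MeOH, rt
Reagents that add atoms: water (O)
Why: NBS should form the bromonium ion of the electron-rich cycloheptene on the α face and water should open it anti at the tertiary C4, so that base closes the trans-bromohydrin by intramolecular SN2 (inversion at C19) to the β-epoxide while carbonate in methanol also cleaves the alkynyl–silicon bond, the enone alkene being too electron-poor to react (bromohydrin formation, then oxirane closure).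

Step 7
Reactants: 12 epoxy enone
Product: 13 ring-contracted keto aldehyde (7-oxo-15,16-dinorlabd-8-en-13-yn-19-al)
Conditions: BF3·OEt2 (0.3 equiv), CH2Cl2, −78 → −40 °C
Reagents that add atoms: none
Why: BF3 coordinates the oxirane oxygen and the C4–O bond ionises at the tertiary carbon while the ring bond C19–C3, anti to it on the α face, migrates from C19 to C4 and the oxygen lone pair closes the C19 formyl group (Meinwald-type semipinacol rearrangement of a trisubstituted epoxide). The closest known reaction type is the Lewis-acid rearrangement of 1-methylcycloalkene oxides and of α-pinene oxide to ring-contracted aldehydes. Ring A is not closed by a cyclisation but arises from the seven-membered ring by a 1,2-alkyl shift that expels C19 and forms the C3–C4 bond. C4 is the only new stereocentre and is set by inversion, so the β-epoxide of step 6 dictates α-methyl (C18, equatorial) and β-formyl (C19, axial), while C5 and C10 are untouched. The step needs migration of C3 in preference to the hydride on C19 (which would give a cycloheptanone) and to proton loss; in the trans-fused bicycle the twist about C4–C19 that brings C3 under the α lobe relaxes the eclipsed oxirane bonds, whereas the twist needed for hydride shift would drive C3 toward the axial C10 methyl. The enone carbonyl and the terminal alkyne should be inert to substoichiometric BF3·OEt2 at low temperature.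

Step 8
Reactants: 13 ring-contracted keto aldehyde
Product: 14 hydroxy enone (19-hydroxy-15,16-dinorlabd-8-en-13-yn-7-one)
Conditions: NaBH4, MeOH–CH2Cl2, −78 °C
Reagents that add atoms: none
Why: Borohydride at −78 °C should reduce only the aldehyde, the conjugated tetrasubstituted enone carbonyl being far less electrophilic (chemoselective hydride reduction).

Step 9
Reactants: 14 hydroxy enone; 15 (diethoxyphosphoryl)acetic acid
Product: 16 phosphonoacetate enone
Conditions: DCC, DMAP (cat.), CH2Cl2, 0 °C → rt
Reagents that add atoms: none
Why: Steglich esterification of the only hydroxyl group should install a phosphonoacetate that masks C19–OH through steps 10–13 and serves as the handle for the final olefination.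

Step 10
Reactants: 16 phosphonoacetate enone
Product: 17 allylic alcohol (7β-OH)
Conditions: NaBH4, CeCl3·7H2O, MeOH, −40 °C
Reagents that add atoms: none
Why: Luche 1,2-reduction should deliver hydride axially on the α face, as for other 10-methyl octalin enones, giving the equatorial 7β-alcohol without touching the ester.

Step 11
Reactants: 17 allylic alcohol (7β-OH)
Product: 20 alkene phosphonoacetate (C7=C8; 9α-H), via sulfonyl hydrazone adduct 18 (not isolated), via allylic diazene 19 (not isolated)
Conditions: PPh3, diethyl azodicarboxylate, N′-isopropylidene-2-nitrobenzenesulfonohydrazide, THF, 0 °C → rt; then CF3CH2OH–H2O (1:1), rt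
Reagents that add atoms: none
Why: Mitsunobu displacement with inversion should place nitrogen on the α face of C7, and after hydrazone hydrolysis and sulfinate loss the 7α-diazene should lose N2 by a retro-ene process that delivers hydrogen suprafacially to the α face of C9 and moves the alkene to C7=C8, fixing C9 with the side chain β (reductive 1,3-transposition of an allylic alcohol).

Step 12
Reactants: 20 alkene phosphonoacetate
Product: 21 diol (7α-OH; 8α-OH)
Conditions: OsO4 (2 mol%), N-methylmorpholine N-oxide, acetone–H2O (5:1), rt
Reagents that add atoms: OsO4 (O=[Os](=O)(=O)=O) as catalytic oxygen carrier; N-methylmorpholine N-oxide (C[N+]1([O-])CCOCC1); water (O)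
Why: Upjohn syn-dihydroxylation of the trisubstituted alkene should occur on the α face, opposite the axial C10 methyl and the axial C19 substituent, setting 7α-OH and 8α-OH with the C8 methyl β, the terminal alkyne reacting much more slowly.

Step 13
Reactants: 21 diol
Product: 22 diene diol phosphonoacetate
Conditions: second-generation Grubbs catalyst (5 mol%), ethylene (1 atm), CH2Cl2, 40 °C
Reagents that add atoms: ethylene (C=C)
Why: Cross enyne metathesis of the terminal alkyne with ethylene should give the 2-substituted buta-1,3-diene directly, no other carbon–carbon multiple bond being present and the hydroxyls and phosphonate being tolerated.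

Step 14
Reactants: 22 diene diol phosphonoacetate; 23 4-hydroxybenzaldehyde
Product: 24 target (E)-4-hydroxycinnamate
Conditions: LiCl, DBU (2.5 equiv), MeCN, rt → 40 °C
Reagents that add atoms: none
Why: Horner–Wadsworth–Emmons olefination under Masamune–Roush conditions should give the (E)-cinnamate, the phenol being carried as its phenoxide and reprotonated on work-up, while the hindered neopentyl ester, the diol and the diene stay intact.

Compound list
1 | (R)-(−)-carvone, (5R)-2-methyl-5-(prop-1-en-2-yl)cyclohex-2-en-1-one | O=C1C(C)=CC[C@@H](C(C)=C)C1 | starting material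
2 | trans-6-methylcarvone: 2,6-dimethyl-5-(prop-1-en-2-yl)cyclohex-2-en-1-one, 6-methyl trans to the isopropenyl group | O=C1C(C)=CC[C@@H](C(C)=C)[C@@H]1C | intermediate
3 | 5-iodopent-1-ene | C=CCCCI | starting material
4 | 2,6-dimethyl-6-(pent-4-en-1-yl)-5-(prop-1-en-2-yl)cyclohex-2-en-1-one, pentenyl trans and 6-methyl cis to the isopropenyl group | O=C1C(C)=CC[C@@H](C(C)=C)[C@]1(C)CCCC=C | intermediate
5 | trans-fused bicyclo[5.4.0]undecadienone: ring B (C5–C10) with 9-oxo and C7=C8; seven-membered ring C10–C1–C2–C3–C19–C4–C5 with C4=C19; methyls on C4, C8, C10; 10β-CH3, 5α-H | O=C1C(C)=CC[C@H]2C(C)=CCCC[C@]12C | intermediate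
6 | (4-bromobut-1-yn-1-yl)trimethylsilane | C[Si](C)(C)C#CCCBr | starting material
7 | [4-(trimethylsilyl)but-3-yn-1-yl]magnesium bromide | C[Si](C)(C)C#CCC[Mg]Br | intermediate
8 | tertiary allylic alcohol: 5 with C9 as C(OH)CH2CH2C≡C–SiMe3 (9β-OH, chain α) | O[C@@]1(CCC#C[Si](C)(C)C)C(C)=CC[C@H]2C(C)=CCCC[C@]12C | intermediate
9 | transposed enone: 7-oxo, C8=C9, C9 carrying CH2CH2C≡C–SiMe3, C4=C19 cycloheptene retained | O=C1C[C@H]2C(C)=CCCC[C@]2(C)C(CCC#C[Si](C)(C)C)=C1C | intermediate
10 | bromohydrin: 9 with 4β-OH (tertiary) and 19α-Br | O=C1C[C@H]2[C@@](C)(O)[C@H](Br)CCC[C@]2(C)C(CCC#C[Si](C)(C)C)=C1C | intermediate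
11 | silyl epoxide: 9 with a 4β,19β-oxirane, alkyne still silylated | O=C1C[C@H]2[C@@]3(C)O[C@H]3CCC[C@]2(C)C(CCC#C[Si](C)(C)C)=C1C | intermediate
12 | epoxy enone: 4β,19β-oxirane, 7-oxo, C8=C9, C9 chain CH2CH2C≡CH | O=C1C[C@H]2[C@@]3(C)O[C@H]3CCC[C@]2(C)C(CCC#C)=C1C | intermediate
13 | 7-oxo-15,16-dinorlabd-8-en-13-yn-19-al (trans-decalin; 4α-CH3, 4β-CHO, 5α-H, 10β-CH3) | O=C1C[C@H]2[C@@](C)(C=O)CCC[C@]2(C)C(CCC#C)=C1C | intermediate
14 | 19-hydroxy-15,16-dinorlabd-8-en-13-yn-7-one | O=C1C[C@H]2[C@@](C)(CO)CCC[C@]2(C)C(CCC#C)=C1C | intermediate
15 | (diethoxyphosphoryl)acetic acid | CCOP(=O)(CC(=O)O)OCC | starting material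
16 | 7-oxo-15,16-dinorlabd-8-en-13-yn-19-yl (diethoxyphosphoryl)acetate | O=C1C[C@H]2[C@@](C)(COC(=O)CP(=O)(OCC)OCC)CCC[C@]2(C)C(CCC#C)=C1C | intermediate
17 | 7β-hydroxy-15,16-dinorlabd-8-en-13-yn-19-yl (diethoxyphosphoryl)acetate | O[C@H]1C[C@H]2[C@@](C)(COC(=O)CP(=O)(OCC)OCC)CCC[C@]2(C)C(CCC#C)=C1C | intermediate
18 | Mitsunobu adduct: 17 with 7β-OH replaced by 7α-N(SO2C6H4-2-NO2)–N=C(CH3)2 | CC(C)=NN([C@@H]1C[C@H]2[C@@](C)(COC(=O)CP(=O)(OCC)OCC)CCC[C@]2(C)C(CCC#C)=C1C)S(=O)(=O)c3ccccc3[N+](=O)[O-] | intermediate
19 | allylic diazene: 7α-N=NH analogue of 17 | N=N[C@@H]1C[C@H]2[C@@](C)(COC(=O)CP(=O)(OCC)OCC)CCC[C@]2(C)C(CCC#C)=C1C | intermediate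
20 | 15,16-dinorlabd-7-en-13-yn-19-yl (diethoxyphosphoryl)acetate (9α-H) | C#CCC[C@H]1C(C)=CC[C@H]2[C@@](C)(COC(=O)CP(=O)(OCC)OCC)CCC[C@@]21C | intermediate
21 | 7α,8α-dihydroxy-15,16-dinorlabd-13-yn-19-yl (diethoxyphosphoryl)acetate | C#CCC[C@H]1[C@](C)(O)[C@H](O)C[C@H]2[C@@](C)(COC(=O)CP(=O)(OCC)OCC)CCC[C@@]21C | intermediate
22 | 7α,8α-dihydroxylabda-13(16),14-dien-19-yl (diethoxyphosphoryl)acetate | C=CC(=C)CC[C@H]1[C@](C)(O)[C@H](O)C[C@H]2[C@@](C)(COC(=O)CP(=O)(OCC)OCC)CCC[C@@]21C | intermediate
23 | 4-hydroxybenzaldehyde | O=Cc1ccc(O)cc1 | starting material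
24 | 7α,8α-dihydroxylabda-13(16),14-dien-19-yl (E)-3-(4-hydroxyphenyl)prop-2-enoate (CNP0254560.2) | C=CC(=C)CC[C@H]1[C@](C)(O)[C@H](O)C[C@H]2[C@@](C)(COC(=O)/C=C/c3ccc(O)cc3)CCC[C@@]21C | target

Total step count: 14
Longest linear sequence: 14 steps (1 → 24)

Steps most likely to fail

Step 7. The C4 cation may undergo 1,2-hydride shift from C19 (a ring-retained ketone) or proton loss faster than ring-bond migration. If the oxirane opens to a free cation before migration, the C4 configuration erodes. The fallback sets out from 9 and comes back at 13. It uses the halohydrin-salt route with two inversions at C4 instead of the direct Lewis-acid rearrangement. Compound 9 is epoxidised with mCPBA (NaHCO3, CH2Cl2, 0 °C) on the open α face to give the 4α,19α-epoxide F1. Heating with LiBr and HMPA in toluene should let bromide open the oxirane at the tertiary C4 with inversion, giving the lithium alkoxide of the 4β-bromo-19α-ol F2. In this salt the C19–C3 bond is anti to the C4–Br bond, so alkoxide-driven migration of C3 with loss of bromide should give the silylated keto aldehyde F3. K2CO3 in MeOH then removes the alkynyl silyl group and gives 13.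

Step 2. SN2 of an unactivated primary iodide at a hindered tetrasubstituted enolate is slow. Enolate equilibration, O-alkylation or elimination of HI can then compete, and diastereocontrol can be lost on warming. The fallback sets out from 2 and comes back at 4. The same enolate is alkylated with the far more reactive allyl bromide, again anti to the isopropenyl group, to give the 6-allyl-6-methyl ketone F4. Hydroboration of its monosubstituted alkene with 9-BBN (THF, 0 °C) should be selective over the isopropenyl group and the hindered carbonyl and give the alkylborane F5. Without isolation, B-alkyl Suzuki–Miyaura coupling with vinyl bromide (PdCl2(dppf), aqueous K3PO4, THF) extends the chain by two carbons and gives 4.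

Step 11. Mitsunobu activation of the hindered allylic alcohol can divert to SN2′ attack or elimination. It can also ionise and lose the clean inversion on which α-delivery of hydrogen to C9 depends. The fallback sets out from 17 and comes back at 20. Compound 17 is formylated with acetic formic anhydride and pyridine to give the 7β-formate F6. With Pd(OAc)2 and PBu3 in refluxing THF, zerovalent palladium should ionise the formate with inversion. Decarboxylation then gives a palladium hydride, which transfers hydrogen to the more substituted allyl terminus C9 on the α face. This gives 20 with loss of CO2.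

Further compounds
F1 | step 7 | 4α,19α-epoxide of 9 (alkyne silylated) | O=C1C[C@H]2[C@]3(C)O[C@@H]3CCC[C@]2(C)C(CCC#C[Si](C)(C)C)=C1C
F2 | step 7 | 4β-bromo-19α-ol (formed as its lithium alkoxide) | O=C1C[C@H]2[C@@](C)(Br)[C@H](O)CCC[C@]2(C)C(CCC#C[Si](C)(C)C)=C1C
F3 | step 7 | 14-(trimethylsilyl)-7-oxo-15,16-dinorlabd-8-en-13-yn-19-al | O=C1C[C@H]2[C@@](C)(C=O)CCC[C@]2(C)C(CCC#C[Si](C)(C)C)=C1C
F4 | step 2 | 6-allyl-6-methylcarvone, allyl trans to the isopropenyl group | O=C1C(C)=CC[C@@H](C(C)=C)[C@]1(C)CC=C
F5 | step 2 | B-alkyl-9-borabicyclo[3.3.1]nonane from F4 | O=C1C(C)=CC[C@@H](C(C)=C)[C@]1(C)CCCB3C4CCCC3CCC4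
F6 | step 11 | 7β-formate of 17 | O=CO[C@H]1C[C@H]2[C@@](C)(COC(=O)CP(=O)(OCC)OCC)CCC[C@]2(C)C(CCC#C)=C1C
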